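No complex can take up incoming ligand that was never charged, so the mean number of exchanges per complex cannot pass the ligand equivalents ε, charged incoming ligand over charged starting complex, which in birch is ε = 1.20.

| setting | grey | amber | blue | birch | elm | larch |
|---|---|---|---|---|---|---|
| starting complex | 0.50 mM | 0.50 mM | 0.50 mM | 0.50 mM | 0.50 mM | 0.50 mM |
| incoming ligand | 0.48 mM | 0.74 mM | 1.4 mM | 0.600 mM | 0.400 mM | 1.25 mM |
| remark | run made earlier | run made earlier | run made earlier |  |  |  |
| time |  |  |  | 2.5 min | 2.5 min | 2.5 min |

| run | time / s | complex with three exchanged / % | complex with one exchanged / % |
|---|---|---|---|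
| grey | 10.0 | 3.1 | 28.8 |
| grey | 12.0 | 5.3 | 27.8 |
| grey | 20.0 | 3.3 | 27.2 |
| grey | 40.0 | 4.3 | 29.2 |
| grey | 80.0 | 6.7 | 28.4 |
| amber | 15.0 | 17.5 | 26.3 |
| amber | 30.0 | 18.5 | 27.0 |
| amber | 50.0 | 17.0 | 26.6 |
| amber | 60.0 | 15.0 | 27.1 |
| amber | 80.0 | 17.9 | 28.2 |
| blue | 10.0 | 60.2 | 9.9 |
| blue | 12.0 | 63.7 | 9.4 |
| blue | 20.0 | 74.9 | 3.3 |
| blue | 40.0 | 83.1 | 1.7 |
| blue | 80.0 | 85.5 | 2.5 |

(readings scatter by 1 percentage point)



- which of these holds the largest part of the starting complex at the end of birch (complex with three exchanged / complex with one exchanged / starting complex / complex with two exchanged)
- which of these holds the largest part of the starting complex at the end of elm (complex with three exchanged / complex with one exchanged / starting complex / complex with two exchanged)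
- which of these holds the largest part of the starting complex at the end of larch (complex with three exchanged / complex with one exchanged / starting complex / complex with two exchanged)
- amount of complex with three exchanged at the end of birch, in percent of the starting complex charged

Two extreme versions bound birch. If each complex took one ligand before any took a second, complex with three exchanged would be absent at this ε. If every ligand went to complexes that finish all their exchanges, its share f would be:

f(max) = ε/3 = 40.0%

The runs place birch between these. This reckoning, which is not the forecast's, replaces each curve of complex with three exchanged by the mean of its readings: grey gives 4.54% at ε = 0.960, and amber gives 17.2% at ε = 1.48. A straight line between them gives, for birch: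

f ≈ 10.4%

Extended to blue, at ε = 2.80, that line gives 49.3%, but the last two blue readings average 84.3%. The curve therefore bends upward, and the line may read high.

The forecast gives 10% for birch, within 7% to 13%, with complex with two exchanged leading there, starting complex in elm and complex with three exchanged in larch. Its ground: “A ligand balance, assuming all incoming ligand is consumed, fits all three runs.”

Birch ends with 9.65% of complex with three exchanged, and complex with one exchanged leads the asked species at 28.7%. Elm ends led by starting complex, larch by complex with three exchanged.

leaving ligand → by-product carried off (k = 0.330 s⁻¹); complex with one exchanged + incoming ligand ⇌ leaving ligand + complex with two exchanged (K = 1.30, k = 3900 M⁻¹ s⁻¹); starting complex + incoming ligand ⇌ leaving ligand + complex with one exchanged (K = 19.0, k = 1900 M⁻¹ s⁻¹); complex with one exchanged ⇌ isomer of the product (K = 1.10, k = 0.290 s⁻¹); complex with two exchanged + incoming ligand ⇌ leaving ligand + complex with three exchanged (K = 14.0, k = 650 M⁻¹ s⁻¹) The forecast's 31 for complex with two exchanged in birch stands against 15.4%, while isomer of the product holds 31.6%. Incoming ligand, the limiting reagent, stands at 0% of its own charge in birch, and birch's forms, the isomer counted once, sum to 1.20 exchanges per complex. Birch with 0.30 mM of starting complex has ε = 2.00, a bound of 66.7%, and 43.6% on the amber–blue line. That flask ends with 37.0% of complex with three exchanged.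

All runs were computed with made-up constants; scatter was added.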